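**Retrosynthetic overview**

1. Target 29 ⇐ 8-ketone 28 (methyl addition from the α face sets C8) ⇐ 8α-alcohol 27 ⇐ bridged lactone 25 by acyl transfer to O16 (spiro butanolide) ⇐ Baeyer–Villiger oxidation of cage ketone 24.
2. Key disconnection: an intramolecular furan–oxyallyl (4+3) cycloaddition (21 → 23) forms C8–C9 and C13–C14 and closes ring B and the oxa-bridged ring. The furan oxygen becomes the 9,13-ether oxygen and furan C2/C5 become the spiro carbons C9/C13.
3. Feature used: in the target, C8 and C14 stand cis on the tetrahydrofuran ring (O, C9, C11, C12, C13). A temporary C8–C15(=O)–C14 ketone bridge, absent from the target, therefore fixes C13 relative to C9 and is cleaved by Baeyer–Villiger oxidation and translactonisation.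
4. Precursor 21 (ring A with the 19,6β-lactone, a 2-furyl group on C10 and a chloromethyl ketone chain on C6) comes from 3-methylcyclohexenone: asymmetric conjugate addition (C10), syn aldol (C5, C6), Shapiro carboxylation/lactonisation, reductive methylation (C4).
5. Ring order: A (starting material) → γ-lactone (step 5) → B and tetrahydrofuran (step 9) → spiro butanolide (step 12).

Key step: step 9

Assumption: the SMILES is read as (4S,5R,6R,8S,9S,10S,13S)-8β-hydroxy-9α,13-epoxylabdane-19,6β:16,15-diolide. Labdane atom numbers (C1–C20) are used for all intermediates, and the catalyst enantiomer in step 2 is the one that gives (S)-configured C10.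

**Route**

Step 1
Reactants: 1 furan-2-ylmethanol
Product: 2 (furan-2-ylmethoxy)tri(propan-2-yl)silane
Conditions: TIPSCl, imidazole, DMF, rt
Reagents that add atoms: chlorotri(propan-2-yl)silane, CC(C)[Si](Cl)(C(C)C)C(C)C
Why: Imidazole-mediated silylation of a primary alcohol; the bulky silyl ether should survive the organometallic, reducing, oxidising and basic steps up to step 12, and no stereocentre is formed.

Step 2
Reactants: 2 (furan-2-ylmethoxy)tri(propan-2-yl)silane; 3 3-methylcyclohex-2-en-1-one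
Product: 7 trimethyl({(3S)-3-methyl-3-[5-({[tri(propan-2-yl)silyl]oxy}methyl)furan-2-yl]cyclohex-1-en-1-yl}oxy)silane, via furyllithium 4 (not isolated), via furylaluminium reagent 5 (not isolated), via aluminium enolate 6 (not isolated)
Conditions: n-BuLi, THF, −78 → 0 °C; Me2AlCl, −78 °C → rt; then 3, Cu(OTf)2 (5 mol %), chiral sulfonate-bridged NHC–Ag complex (2.5 mol %), THF, −30 °C; TMSOTf, −78 °C
Reagents that add atoms: trimethylsilyl trifluoromethanesulfonate, C[Si](C)(C)OS(=O)(=O)C(F)(F)F
Why: Copper–NHC-catalysed asymmetric conjugate addition of an aryl(dimethyl)aluminium reagent to a β-substituted cyclohexenone, in which the furyl group should transfer in preference to methyl and the catalyst enantiomer sets the quaternary centre C10 as S, followed by O-silylation of the regiodefined aluminium enolate so that the C4=C5 enol ether is kept for step 3.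

Step 3
Reactants: 7 trimethyl({(3S)-3-methyl-3-[5-({[tri(propan-2-yl)silyl]oxy}methyl)furan-2-yl]cyclohex-1-en-1-yl}oxy)silane; 8 pent-4-enal
Product: 11 (2S,3S)-2-[(1R)-1-hydroxypent-4-en-1-yl]-3-methyl-3-[5-({[tri(propan-2-yl)silyl]oxy}methyl)furan-2-yl]cyclohexan-1-one, via lithium enolate 9 (not isolated), via zirconium enolate 10 (not isolated)
Conditions: MeLi, THF, 0 °C; Cp2ZrCl2, −78 °C; 8, −78 °C; aq. NH4Cl
Reagents that add atoms: none
Why: Directed aldol addition of a regiodefined zirconium enolate, a reaction type that gives syn aldols irrespective of enolate geometry; the aldehyde should attack C5 anti to the pseudoaxial furyl group on the neighbouring quaternary carbon, which sets C5 (C6 unit trans to furyl) and, through the syn preference, C6.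

Step 4
Reactants: 11 (2S,3S)-2-[(1R)-1-hydroxypent-4-en-1-yl]-3-methyl-3-[5-({[tri(propan-2-yl)silyl]oxy}methyl)furan-2-yl]cyclohexan-1-one; 12 2,4,6-tri(propan-2-yl)benzenesulfonohydrazide
Product: 13 (E)-2,4,6-tri(propan-2-yl)benzenesulfonylhydrazone of ketone 11
Conditions: 12, THF, 4 Å MS, rt
Reagents that add atoms: none
Why: Condensation of the ketone to an arylsulfonylhydrazone (Shapiro precursor) under neutral drying conditions that should leave the aldol, the furfuryl silyl ether and all stereocentres untouched.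

Step 5
Reactants: 13 (E)-2,4,6-tri(propan-2-yl)benzenesulfonylhydrazone of ketone 11
Product: 16 (3R,3aR,4S)-3-(but-3-en-1-yl)-4-methyl-4-[5-({[tri(propan-2-yl)silyl]oxy}methyl)furan-2-yl]-3a,4,5,6-tetrahydro-2-benzofuran-1(3H)-one, via vinyllithium 14 (not isolated), via hydroxy acid 15 (not isolated)
Conditions: n-BuLi (3.5 equiv), TMEDA, THF, −78 → 0 °C; CO2, −78 °C; 1 M HCl, 0 °C
Reagents that add atoms: carbon dioxide, O=C=O
Why: Shapiro reaction: deprotonation of N–H, O–H and the less hindered α-CH2 (C3) gives, after loss of sulfinate and dinitrogen, the C4 vinyllithium, whose carboxylation places C19 on C4; the γ-hydroxy acid should close the γ-lactone on acidification with retention at C6.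

Step 6
Reactants: 16 (3R,3aR,4S)-3-(but-3-en-1-yl)-4-methyl-4-[5-({[tri(propan-2-yl)silyl]oxy}methyl)furan-2-yl]-3a,4,5,6-tetrahydro-2-benzofuran-1(3H)-one
Product: 18 (3R,3aR,4S,7aS)-3-(but-3-en-1-yl)-4,7a-dimethyl-4-[5-({[tri(propan-2-yl)silyl]oxy}methyl)furan-2-yl]hexahydro-2-benzofuran-1(3H)-one, via lactone enolate 17 (not isolated)
Conditions: Li (2.2 equiv), NH3(l)/THF, −78 °C; MeI, −78 → −33 °C
Reagents that add atoms: iodomethane, CI
Why: Dissolving-metal reductive alkylation: conjugate reduction of the enoate gives the lactone enolate regiospecifically, and iodomethane should enter on the α face (cis to H-5, away from the C7 chain and the axial C10 methyl group) to give the cis-fused lactone, which sets the quaternary centre C4.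

Step 7
Reactants: 18 (3R,3aR,4S,7aS)-3-(but-3-en-1-yl)-4,7a-dimethyl-4-[5-({[tri(propan-2-yl)silyl]oxy}methyl)furan-2-yl]hexahydro-2-benzofuran-1(3H)-one
Product: 19 (3R,3aR,4S,7aS)-4,7a-dimethyl-3-(3-oxobutyl)-4-[5-({[tri(propan-2-yl)silyl]oxy}methyl)furan-2-yl]hexahydro-2-benzofuran-1(3H)-one
Conditions: PdCl2 (10 mol %), CuCl, O2 (1 atm), DMF/H2O 7:1, rt
Reagents that add atoms: water, O
Why: Tsuji–Wacker oxidation of the terminal alkene with Markovnikov selectivity to the methyl ketone; the 2,5-disubstituted furan has no free α position and no stereocentre is touched.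

Step 8
Reactants: 19 (3R,3aR,4S,7aS)-4,7a-dimethyl-3-(3-oxobutyl)-4-[5-({[tri(propan-2-yl)silyl]oxy}methyl)furan-2-yl]hexahydro-2-benzofuran-1(3H)-one
Product: 21 (3R,3aR,4S,7aS)-3-(4-chloro-3-oxobutyl)-4,7a-dimethyl-4-[5-({[tri(propan-2-yl)silyl]oxy}methyl)furan-2-yl]hexahydro-2-benzofuran-1(3H)-one, via ketone enolate 20 (not isolated)
Conditions: LDA, THF, −78 °C; TsCl, −78 → 0 °C; aq. NH4Cl
Reagents that add atoms: 4-methylbenzenesulfonyl chloride, Cc1ccc(cc1)S(Cl)(=O)=O
Why: Kinetic deprotonation of the methyl ketone at the methyl group and α-chlorination of the lithium enolate with a sulfonyl chloride as Cl+ donor, which avoids electrophilic halogenating agents that would attack the furan; the lactone has no α hydrogen.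

Step 9
Reactants: 21 (3R,3aR,4S,7aS)-3-(4-chloro-3-oxobutyl)-4,7a-dimethyl-4-[5-({[tri(propan-2-yl)silyl]oxy}methyl)furan-2-yl]hexahydro-2-benzofuran-1(3H)-one
Product: 23 15-oxo-16-{[tri(propan-2-yl)silyl]oxy}-9α,13-epoxy-17-nor-8α,15-cyclolabd-11-en-19,6β-olide (8β-H), via oxyallyl cation 22 (not isolated)
Conditions: Et3N (3 equiv), CF3CH2OH (0.02 M), 0 °C → rt
Reagents that add atoms: none
Why: Triethylamine enolises the chloromethyl ketone towards C8 and the fluoroalcohol assists loss of chloride to give the 2-oxidoallyl cation 22, which adds across C2/C5 of the tethered 2,5-disubstituted furan in a (4+3) cycloaddition, the known intramolecular oxyallyl–furan cycloaddition of ω-furylalkyl α-chloro ketones. Ring B closes through the C8–C9 bond as a six-membered carbocycle with a chair-like tether whose C5–C6 and C5–C10 bonds are already fixed by the cis-fused lactone and the trans-diequatorial substituents of ring A; the second bond, C13–C14, closes the oxa-bridged seven-membered ring, in which the furan oxygen becomes the 9,13-ether oxygen. C13 is controlled by topology, because the suprafacial addition places C8 and C14 on the same face of the new dihydrofuran, which is the C9/C13 relationship of the target; C8 is controlled by the requirement that the central oxyallyl carbon C15 lies over the furan, that is anti to C10 and equatorial (8α) on ring B. C9 is controlled by C10 through the forming chair: the furan can place either its oxygen or its C3–H (C11) in the axial site on the α face, and the smaller oxygen is expected there, which gives the 9α-O, 9β-C11 arrangement. The step therefore needs only this facial selectivity at the furan, which the rigid bicyclic lactone and the axial C10 methyl group should secure; the C8 centre made here is later turned into a ketone, so its configuration is not critical.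

Step 10
Reactants: 23 15-oxo-16-{[tri(propan-2-yl)silyl]oxy}-9α,13-epoxy-17-nor-8α,15-cyclolabd-11-en-19,6β-olide
Product: 24 15-oxo-16-{[tri(propan-2-yl)silyl]oxy}-9α,13-epoxy-17-nor-8α,15-cyclolabdan-19,6β-olide
Conditions: H2 (1 atm), 10% Pd/C, EtOAc, rt
Reagents that add atoms: none
Why: Heterogeneous syn hydrogenation of the strained cis-disubstituted bridge alkene removes the only C=C bond before the peracid step and creates no stereocentre.

Step 11
Reactants: 24 15-oxo-16-{[tri(propan-2-yl)silyl]oxy}-9α,13-epoxy-17-nor-8α,15-cyclolabdan-19,6β-olide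
Product: 25 8α-hydroxy-16-{[tri(propan-2-yl)silyl]oxy}-9α,13-epoxy-17-norlabdan-15-oic acid 19,6β-olide 15,8-lactone
Conditions: mCPBA, NaHCO3, CH2Cl2, 0 °C → rt
Reagents that add atoms: 3-chloroperoxybenzoic acid, OOC(=O)c1cccc(Cl)c1
Why: Baeyer–Villiger oxidation in which the secondary carbon C8 should migrate in preference to the primary C14, with retention, so that oxygen is inserted between C8 and C15 and the ketone bridge becomes the C8–O–C15(=O)–C14 lactone.

Step 12
Reactants: 25 8α-hydroxy-16-{[tri(propan-2-yl)silyl]oxy}-9α,13-epoxy-17-norlabdan-15-oic acid 19,6β-olide 15,8-lactone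
Product: 27 8α-hydroxy-9α,13-epoxy-17-norlabdane-19,6β:16,15-diolide, via primary alcohol 26 (not isolated)
Conditions: TBAF, THF, 0 °C → rt; aq. NH4Cl
Reagents that add atoms: none
Why: Fluoride desilylation frees the C16 alkoxide, which attacks the C15 carbonyl in a 5-exo-trig transacylation; the strained bridged seven-membered lactone of a secondary alcohol is exchanged for the spiro γ-butyrolactone, and C9 and C13 are not touched.

Step 13
Reactants: 27 8α-hydroxy-9α,13-epoxy-17-norlabdane-19,6β:16,15-diolide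
Product: 28 8-oxo-9α,13-epoxy-17-norlabdane-19,6β:16,15-diolide
Conditions: Dess–Martin periodinane, NaHCO3, CH2Cl2, rt
Reagents that add atoms: none
Why: Dess–Martin oxidation of the secondary alcohol under buffered non-basic conditions, chosen because the product is a β-acyloxy ketone that could lose the 6β-carboxylate by E1cB elimination under base.

Step 14
Reactants: 28 8-oxo-9α,13-epoxy-17-norlabdane-19,6β:16,15-diolide
Product: 29 (13S)-8β-hydroxy-9α,13-epoxylabdane-19,6β:16,15-diolide (target)
Conditions: MeLi, CeCl3 (anhydrous), THF, −78 °C; aq. NH4Cl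
Reagents that add atoms: methyllithium, [Li]C
Why: 1,2-Addition of a weakly basic organocerium reagent, selective for the ketone over the two lactones; the methyl group should enter equatorially from the α face because the β face of C8 is blocked by the syn-axial C10 methyl group and the 6β-oxygen, which gives the axial 8β-hydroxyl and the 8α-methyl group.

**Compound list**

1 | furan-2-ylmethanol | OCc1ccco1 | starting material
2 | (furan-2-ylmethoxy)tri(propan-2-yl)silane | CC(C)[Si](OCc1ccco1)(C(C)C)C(C)C | intermediate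
3 | 3-methylcyclohex-2-en-1-one | CC1=CC(=O)CCC1 | starting material
4 | [5-({[tri(propan-2-yl)silyl]oxy}methyl)furan-2-yl]lithium | [Li]c1ccc(CO[Si](C(C)C)(C(C)C)C(C)C)o1 | intermediate
5 | dimethyl[5-({[tri(propan-2-yl)silyl]oxy}methyl)furan-2-yl]aluminium | C[Al](C)c1ccc(CO[Si](C(C)C)(C(C)C)C(C)C)o1 | intermediate
6 | dimethylaluminium (3S)-3-methyl-3-[5-({[tri(propan-2-yl)silyl]oxy}methyl)furan-2-yl]cyclohex-1-en-1-olate | C[Al](C)OC1=C[C@](C)(CCC1)c1ccc(CO[Si](C(C)C)(C(C)C)C(C)C)o1 | intermediate
7 | trimethyl({(3S)-3-methyl-3-[5-({[tri(propan-2-yl)silyl]oxy}methyl)furan-2-yl]cyclohex-1-en-1-yl}oxy)silane | C[Si](C)(C)OC1=C[C@](C)(CCC1)c1ccc(CO[Si](C(C)C)(C(C)C)C(C)C)o1 | intermediate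
8 | pent-4-enal | C=CCCC=O | starting material
9 | lithium (3S)-3-methyl-3-[5-({[tri(propan-2-yl)silyl]oxy}methyl)furan-2-yl]cyclohex-1-en-1-olate | [Li]OC1=C[C@](C)(CCC1)c1ccc(CO[Si](C(C)C)(C(C)C)C(C)C)o1 | intermediate
10 | chloridobis(cyclopentadienyl)zirconium (3S)-3-methyl-3-[5-({[tri(propan-2-yl)silyl]oxy}methyl)furan-2-yl]cyclohex-1-en-1-olate | Cl[Zr](OC1=C[C@](C)(CCC1)c1ccc(CO[Si](C(C)C)(C(C)C)C(C)C)o1)(C1C=CC=C1)C1C=CC=C1 | intermediate
11 | (2S,3S)-2-[(1R)-1-hydroxypent-4-en-1-yl]-3-methyl-3-[5-({[tri(propan-2-yl)silyl]oxy}methyl)furan-2-yl]cyclohexan-1-one (side chain trans to furyl; syn aldol) | O=C1CCC[C@](C)(c2ccc(CO[Si](C(C)C)(C(C)C)C(C)C)o2)[C@H]1[C@H](O)CCC=C | intermediate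
12 | 2,4,6-tri(propan-2-yl)benzenesulfonohydrazide | CC(C)c1cc(C(C)C)c(S(=O)(=O)NN)c(C(C)C)c1 | starting material
13 | (E)-2,4,6-tri(propan-2-yl)benzenesulfonylhydrazone of ketone 11 | CC(C)c1cc(C(C)C)c(S(=O)(=O)N/N=C2\CCC[C@](C)(c3ccc(CO[Si](C(C)C)(C(C)C)C(C)C)o3)[C@H]2[C@H](O)CCC=C)c(C(C)C)c1 | intermediate
14 | C4-lithio cyclohexene with lithium alkoxide at C6 (vinyllithium from 13) | [Li]C1=CCC[C@](C)(c2ccc(CO[Si](C(C)C)(C(C)C)C(C)C)o2)[C@H]1[C@H](O[Li])CCC=C | intermediate
15 | (5S,6R)-6-[(1R)-1-hydroxypent-4-en-1-yl]-5-methyl-5-[5-({[tri(propan-2-yl)silyl]oxy}methyl)furan-2-yl]cyclohex-1-ene-1-carboxylic acid | OC(=O)C1=CCC[C@](C)(c2ccc(CO[Si](C(C)C)(C(C)C)C(C)C)o2)[C@H]1[C@H](O)CCC=C | intermediate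
16 | (3R,3aR,4S)-3-(but-3-en-1-yl)-4-methyl-4-[5-({[tri(propan-2-yl)silyl]oxy}methyl)furan-2-yl]-3a,4,5,6-tetrahydro-2-benzofuran-1(3H)-one | C=CCC[C@H]1OC(=O)C2=CCC[C@](C)(c3ccc(CO[Si](C(C)C)(C(C)C)C(C)C)o3)[C@@H]12 | intermediate
17 | lithium enolate of the saturated lactone (C19–O–Li; C19=C4) | C=CCC[C@H]1OC(O[Li])=C2CCC[C@](C)(c3ccc(CO[Si](C(C)C)(C(C)C)C(C)C)o3)[C@@H]12 | intermediate
18 | (3R,3aR,4S,7aS)-3-(but-3-en-1-yl)-4,7a-dimethyl-4-[5-({[tri(propan-2-yl)silyl]oxy}methyl)furan-2-yl]hexahydro-2-benzofuran-1(3H)-one (cis-fused lactone) | C=CCC[C@H]1OC(=O)[C@@]2(C)CCC[C@](C)(c3ccc(CO[Si](C(C)C)(C(C)C)C(C)C)o3)[C@@H]12 | intermediate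
19 | (3R,3aR,4S,7aS)-4,7a-dimethyl-3-(3-oxobutyl)-4-[5-({[tri(propan-2-yl)silyl]oxy}methyl)furan-2-yl]hexahydro-2-benzofuran-1(3H)-one | CC(=O)CC[C@H]1OC(=O)[C@@]2(C)CCC[C@](C)(c3ccc(CO[Si](C(C)C)(C(C)C)C(C)C)o3)[C@@H]12 | intermediate
20 | kinetic lithium enolate of methyl ketone 19 (terminal CH2=C(OLi)) | [Li]OC(=C)CC[C@H]1OC(=O)[C@@]2(C)CCC[C@](C)(c3ccc(CO[Si](C(C)C)(C(C)C)C(C)C)o3)[C@@H]12 | intermediate
21 | (3R,3aR,4S,7aS)-3-(4-chloro-3-oxobutyl)-4,7a-dimethyl-4-[5-({[tri(propan-2-yl)silyl]oxy}methyl)furan-2-yl]hexahydro-2-benzofuran-1(3H)-one | ClCC(=O)CC[C@H]1OC(=O)[C@@]2(C)CCC[C@](C)(c3ccc(CO[Si](C(C)C)(C(C)C)C(C)C)o3)[C@@H]12 | intermediate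
22 | 2-oxidoallyl cation (C14H2=C15(O−)–C8H(+)–C7) tethered to the furan | C=C([O-])[CH+]C[C@H]1OC(=O)[C@@]2(C)CCC[C@](C)(c3ccc(CO[Si](C(C)C)(C(C)C)C(C)C)o3)[C@@H]12 | intermediate
23 | 15-oxo-16-{[tri(propan-2-yl)silyl]oxy}-9α,13-epoxy-17-nor-8α,15-cyclolabd-11-en-19,6β-olide (8β-H) | O=C1C[C@]2(CO[Si](C(C)C)(C(C)C)C(C)C)C=C[C@@]3(O2)[C@H]1C[C@H]4OC(=O)[C@@]5(C)CCC[C@@]3(C)[C@@H]45 | intermediate
24 | 15-oxo-16-{[tri(propan-2-yl)silyl]oxy}-9α,13-epoxy-17-nor-8α,15-cyclolabdan-19,6β-olide | O=C1C[C@]2(CO[Si](C(C)C)(C(C)C)C(C)C)CC[C@@]3(O2)[C@H]1C[C@H]4OC(=O)[C@@]5(C)CCC[C@@]3(C)[C@@H]45 | intermediate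
25 | 8α-hydroxy-16-{[tri(propan-2-yl)silyl]oxy}-9α,13-epoxy-17-norlabdan-15-oic acid 19,6β-olide 15,8-lactone | O=C1C[C@]2(CO[Si](C(C)C)(C(C)C)C(C)C)CC[C@@]3(O2)[C@H](O1)C[C@H]4OC(=O)[C@@]5(C)CCC[C@@]3(C)[C@@H]45 | intermediate
26 | 8α,16-dihydroxy-9α,13-epoxy-17-norlabdan-15-oic acid 19,6β-olide 15,8-lactone | O=C1C[C@]2(CO)CC[C@@]3(O2)[C@H](O1)C[C@H]4OC(=O)[C@@]5(C)CCC[C@@]3(C)[C@@H]45 | intermediate
27 | 8α-hydroxy-9α,13-epoxy-17-norlabdane-19,6β:16,15-diolide | O[C@@H]1C[C@H]2OC(=O)[C@@]3(C)CCC[C@@](C)([C@@H]23)[C@@]12CC[C@]1(COC(=O)C1)O2 | intermediate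
28 | 8-oxo-9α,13-epoxy-17-norlabdane-19,6β:16,15-diolide | O=C1C[C@H]2OC(=O)[C@@]3(C)CCC[C@@](C)([C@@H]23)[C@@]12CC[C@]1(COC(=O)C1)O2 | intermediate
29 | (13S)-8β-hydroxy-9α,13-epoxylabdane-19,6β:16,15-diolide | C[C@]1(O)C[C@H]2OC(=O)[C@@]3(C)CCC[C@@](C)([C@@H]23)[C@@]12CC[C@]1(COC(=O)C1)O2 | target

**Step count and risks**

Total step count: 14. Longest linear sequence: 14 steps (from 1).

Steps most likely to fail:

1. Step 9. The tethered oxyallyl cation may add to the other face of the furan (C11 instead of the ring oxygen in the axial site, which would give the C9/C13-epimeric cage), or it may be captured by the solvent or collapse by Favorskii rearrangement before it reaches the hindered furan carbon. The fallback sets out from 19 and comes back at 25. It closes ring B under thermodynamic control by aldol chemistry and sets C13 with a nucleophile delivered from the 8-oxygen. The furan of 19 is opened with singlet oxygen (O2, methylene blue, hν, CH2Cl2, −78 °C, then Me2S) to the (Z)-ene-1,4-dione F1, and hydrogenation (H2, Pd/C, EtOAc) gives the saturated triketone F2. Under mild reversible aldol conditions (K2CO3, MeOH, 0 °C → rt) the C8 enolate of the methyl ketone should add to the C9 ketone; the tertiary 9-hydroxyl, axial because the larger C11 chain takes the equatorial site, then closes onto the C13 ketone to give the lactol F3 with an equatorial 8α-acetyl group. Baeyer–Villiger oxidation of the acetyl group (mCPBA, NaHCO3) gives the 8α-acetate F4. Enolisation and ionisation of the lactol (LiHMDS, TMSCl, THF, −78 °C; then TMSOTf) should add the acetate carbon (C14) to the C13 oxocarbenium ion from the side of the 8-oxygen, which fixes C13 through the tether and gives 25.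

2. Step 3. The aldol may give poor syn/anti control at C6, or the aldehyde may approach C5 from both faces of the enolate. The fallback sets out from 7 and comes back at 11. It uses an aldol of the opposite, more dependable sense and then inverts C6. The lithium enolate from 7 (MeLi) is converted into the dicyclohexylboron enolate (Cy2BCl, −78 °C), whose chair transition state should give the anti aldol F5, the C6 epimer of 11. Mitsunobu esterification (PhCO2H, PPh3, DIAD, THF, 0 °C) inverts C6 and gives the benzoate F6, and mild methanolysis (K2CO3, MeOH, 0 °C) gives 11.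

3. Step 2. The functionalised furyl group may transfer slowly or unselectively from aluminium (competing methyl transfer, low enantioselectivity), or the regiodefined enolate may be lost before silylation. The fallback sets out from 2 and comes back at 7. It makes the quaternary centre by adding the methyl group instead of the furyl group. Furyllithium 4 (from 2 and n-BuLi) is added to 3-ethoxycyclohex-2-en-1-one, and acidic work-up (1,2-addition, then hydrolysis and loss of ethanol) gives the 3-furylcyclohexenone F7. Copper-catalysed asymmetric conjugate addition of trimethylaluminium (CuTC, chiral phosphoramidite, Et2O, −30 °C) with TMSOTf trapping of the aluminium enolate gives 7, the ligand enantiomer being chosen for (S)-configured C10.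

Further compounds
F1 | step 9 | (Z)-ene-1,4-dione from oxidative opening of the furan of 19 (C9 and C13 ketones, C11=C12 cis) | CC(=O)CC[C@H]1OC(=O)[C@@]2(C)CCC[C@](C)(C(=O)/C=C\C(=O)CO[Si](C(C)C)(C(C)C)C(C)C)[C@@H]12
F2 | step 9 | saturated triketone (C9, C13 and C15 ketones) | CC(=O)CC[C@H]1OC(=O)[C@@]2(C)CCC[C@](C)(C(=O)CCC(=O)CO[Si](C(C)C)(C(C)C)C(C)C)[C@@H]12
F3 | step 9 | 8α-acetyl-13-hydroxy-9α,13-epoxy lactol with ring B closed (19,6β-olide; anomeric mixture at C13) | CC(=O)[C@@H]1C[C@H]2OC(=O)[C@@]3(C)CCC[C@@](C)([C@@H]23)[C@@]12CCC(O)(CO[Si](C(C)C)(C(C)C)C(C)C)O2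
F4 | step 9 | 8α-acetoxy-13-hydroxy-9α,13-epoxy lactol (19,6β-olide; anomeric mixture at C13) | CC(=O)O[C@@H]1C[C@H]2OC(=O)[C@@]3(C)CCC[C@@](C)([C@@H]23)[C@@]12CCC(O)(CO[Si](C(C)C)(C(C)C)C(C)C)O2
F5 | step 3 | (2S,3S)-2-[(1S)-1-hydroxypent-4-en-1-yl]-3-methyl-3-[5-({[tri(propan-2-yl)silyl]oxy}methyl)furan-2-yl]cyclohexan-1-one (anti aldol) | O=C1CCC[C@](C)(c2ccc(CO[Si](C(C)C)(C(C)C)C(C)C)o2)[C@H]1[C@@H](O)CCC=C
F6 | step 3 | benzoate of 11 (C6 inverted relative to F5) | O=C1CCC[C@](C)(c2ccc(CO[Si](C(C)C)(C(C)C)C(C)C)o2)[C@H]1[C@H](OC(=O)c1ccccc1)CCC=C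
F7 | step 2 | 3-[5-({[tri(propan-2-yl)silyl]oxy}methyl)furan-2-yl]cyclohex-2-en-1-one | O=C1C=C(CCC1)c1ccc(CO[Si](C(C)C)(C(C)C)C(C)C)o1
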